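## The problem

The target joins a C20 abietane and a C19 20-nor-abietane (abietane numbering, primes for the nor half). The left half is an 11-hydroxy-12-oxo quinone methide (C7=C8, C9=C11, C13=C14). The right half has an aromatic ring B' carrying the 6'-phenol and a ring C' that is a 12'-hydroxy-11'-oxo cyclohexadienone. The halves share one C–C bond (C7–C14') and one ether bond (O14–C14'); these close the five-membered ring D (O14, C14, C8, C7, C14') and make C14' a spiro quaternary carbon bearing O14, C7, C8' and C13'. There are four stereocentres: C5 and C10 (natural trans-fused series), the S carbinol C1' beside the C11' ketone, and C14', whose aromatic neighbour C8' lies on the β-face (the side of the C10 methyl group) and whose C13' lies on the α-face. In the target C7 is sp2, so C5/C10 cannot steer C14' directly, and C1' is too remote to be set by anything but a reagent. The quinone methide, the diosphenol and the tertiary, doubly activated C14'–O bond rule out late hydrogenolysis, strong Lewis acids and prolonged base, and every catechol or naphthalenediol on the way is air-sensitive. The enabling feature is that C14' becomes the β-carbon of the C12' carbonyl once ring C' is an 11',12'-ortho-quinone, while O14 sits four bonds away (O14–C14–C8–C7–C14'). Ring D is therefore the retron of a 5-exo oxa-Michael addition, and a C7 that is still sp3 at that moment can carry the C5/C10 information to C14' before it is erased.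

## Retrosynthesis

**Last oxidation (33 ⇒ 32 ⇒ 30).** The phenol silyl ether of 32 is removed last. In 32 the C11 oxygen, the C7=C8 double bond and the loss of the C7 stereocentre are traced back to one operation: ortho-oxidation of the 12-phenol 30 to the 11,12-quinone 31, which tautomerises to the quinone methide. The neighbouring cut, a left catechol carried through the synthesis, would need O11 installed early and a protecting group that deactivates the ring during the key step. Carrying the left ring as a 12,14-resorcinol removes both needs, because a resorcinol cannot be oxidised to a quinone. The forward step must pick the electron-rich left phenol in the presence of the diosphenol.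

**Ring D (30 ⇒ 28, key step).** The O14–C14' bond is cut. Oxidation of the naphthalene-11',12'-diol 28 gives the ortho-quinone 29, and the 14-hydroxyl adds to C14'. This cut is preferred over cuts through C7–C14' or through ring C' at the spiro stage because it needs no carbon–carbon bond formation at a quaternary centre and delivers ring C' at its final oxidation level. Precursor 28 is an open diarylmethine with one fewer ring and one fewer stereocentre. The forward reaction has to oxidise only the right half and add O14 to one face of C14'; the 7α-hydrogen is there to direct that.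

**C7–C14' bond (28 ⇒ 27 ⇒ 24 + 10).** The biaryl-methine bond is cut at the alkene level: styrene 27 comes from a Negishi coupling of aryl bromide 24 (as its zinc reagent) with enol triflate 10. The obvious neighbour, acid-mediated Friedel–Crafts alkylation of a C7 cation, would bring the naphthyl group in from the α-face. That gives the pseudo-axial 7α-aryl epimer, in which the aryl group points away from O14 and which, by the model used here, would relay the wrong configuration to C14'. Making the aryl bond first and delivering hydrogen afterwards reverses this: H2 adds to C6=C7 of 27 from the α-face, away from the axial C10 and C4 methyl groups, so the aryl group ends up 7β and pseudo-equatorial, next to O14. The same hydrogenation removes all four benzyl ethers, so 28 appears with exactly the hydroxyls the key step needs.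

**Left half (10 ⇒ 9 ⇒ 8 ⇒ 7 ⇒ 6 ⇒ 5 ⇒ 1).** The triflate comes from ketone 9. Its two oxygens are traced to the aryl bromides of 7 via diol 8, the C7 ketone to benzylic oxidation of dibromide 6, and the bromines to electrophilic substitution of abieta-8,11,13-triene 5 at the two positions ortho to the isopropyl group. Compound 5 is (+)-dehydroabietic acid 1 with its carboxyl reduced to methyl. The chiral pool fixes C5 and C10, and the order (bromination, then CrO3, then C–O formation) keeps the ring electron-poor during the chromium step.

**Right half (24 ⇒ 23 ⇒ 22 ⇒ 20 ⇒ 15 + 17).** The bromine of 24 is placed para to O11' by NBS. The carbinol of 23 comes from asymmetric transfer hydrogenation of tetralone-type ketone 22, where aryl versus methylene differentiation is at its best. The benzyl ethers of 22 come from reductive benzylation of ortho-quinone 20. Ring B' of 20 is cut across C7'–C8' and C9'–C10': a Diels–Alder reaction between 3-isopropyl-1,2-benzoquinone 17 and the 2-silyloxy diene unit of triene 15, followed by dehydrogenation. This builds the whole tricycle with the C6' oxygen in place as a silyl ether that survives to the last step.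

**Diene and dienophile (15 ⇒ 14 ⇒ 12 ⇒ 11; 17 ⇒ 16).** Triene 15 is the bis(silyl enol ether) of enedione 14. Silylating both ketones removes the question of which one enolises. Enedione 14 comes from Stork–Danheiser addition of 1-ethoxyvinyllithium to vinylogous ester 12, made from 4,4-dimethylcyclohexane-1,3-dione 11; this sequence puts the acetyl group on the carbonyl carbon next to the gem-dimethyl group. Quinone 17 is the oxidation product of 3-isopropylcatechol 16.

## Roads not taken

**Alternative 1:** ring C' is cut at C13'–C14' and C11'–C12'. Irradiation at 365 nm of an ortho-formylaryl dihydrobenzofuran would give a photoenol that adds to an isopropyl-bearing nitroalkene, producing the spiro nitro alcohol A1.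
- Merits: the quaternary carbon is made by irreversible C–C bond formation, and a C7 stereocentre could steer it much as in the chosen plan.
- Weak points: the reacting terminus of the photoenol is fully substituted and sits in the dihydrofuran ring, and it must bond to the nitroalkene carbon that carries the isopropyl group, so two congested centres are joined. Reketonisation of the photoenol competes. A1 still needs alcohol oxidation and a Nef-type conversion to reach the diosphenol, and its three new stereocentres are discarded. The substrate already requires both the C7–C14' and the O14–C14' bonds, so the hard bonds are only moved upstream.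
- Comparison: the chosen plan relies on a reversible C–O addition, which is its weaker point next to the C–C bond formation of A1. Against that it reaches ring C' at the correct oxidation level in the same step and from simpler fragments.

**Alternative 2:** rings A and B of the left half are cut at C4–C5 and C9–C10. A chiral Brønsted-acid-assisted Lewis acid (SnCl4 with a BINOL monoether) would cyclise a 3-geranyl-2-arylbenzofuran to A2.
- Merits: two rings and both left-half stereocentres form in one step from an achiral chain. No chiral-pool editing is needed, whereas the chosen plan spends eight steps on turning dehydroabietic acid into 10. On left-half step economy this road is better.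
- Weak points: enantioselectivity of such cyclisations is rarely complete, and the target is wanted as a single enantiomer. In A2, C14' is an aromatic benzofuran carbon, so the spiro centre and ring C' still have to be made by a dearomatising annulation for which A2 offers no control element. Three aryl methyl ethers must be removed late.
- Comparison: the chosen plan sets absolute configuration securely from dehydroabietic acid and has a defined relay for C14'.

**Alternative 3:** rings A', B' and C' are cut together at C8'–C9', C5'–C10' and C6'–C7'. RhCl(PPh3)3 would cyclotrimerise a tethered triyne to the boronate A3.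
- Merits: very convergent; the aromatic ring is made last and the boronate gives the C6' phenol by a mild oxidation, cleaner than carrying a silyl ether from the diene as the chosen plan does.
- Weak points: the triyne must already contain the spiro quaternary carbon C14' with its ether, its enol ether and an ethynyl group, so the hardest stereocentre has to be built on a propargylic centre with no obvious control. A fully intramolecular cyclotrimerisation through three different tethers, with an ynone and an alkynylboronate, is a demanding substrate.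
- Comparison: the chosen plan is less convergent in ring construction but solves C14' with a relay that the route creates anyway.

Key step: step 19

Remarks on the chemistry:
- Assumption: acid-catalysed enol etherification of dione 11 is taken to occur at the carbonyl remote from the gem-dimethyl group, as in related 4,4-disubstituted cyclohexane-1,3-diones; a minor regioisomer would be removed by chromatography.
- Faces are given relative to the abietane skeleton: β is the side of the C10 methyl group.
- Compound 28 is the precursor and compound 30 the product of the key step.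

## Route

Step 1
Reactants: 1 (+)-dehydroabietic acid
Product: 2 dehydroabietinol (abieta-8,11,13-trien-18-ol; 5α-H, 10β-CH3)
Conditions: LiAlH4, THF, 0 °C to reflux; aqueous NaOH work-up
Reagents that add atoms: none
Why: Hydride reduction of the carboxylic acid to the primary alcohol; no stereocentre is involved.

Step 2
Reactants: 2 dehydroabietinol
Product: 3 dehydroabietinal (abieta-8,11,13-trien-18-al)
Conditions: Dess–Martin periodinane, NaHCO3, CH2Cl2, 0 to 20 °C
Reagents that add atoms: none
Why: Dess–Martin oxidation of a neopentyl primary alcohol; the aldehyde has no α-hydrogen and cannot epimerise.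

Step 3
Reactants: 3 dehydroabietinal
Product: 5 abieta-8,11,13-triene (5α-H, 10β-CH3), via hydrazone 4 (not isolated)
Conditions: N2H4·H2O, KOH, diethylene glycol, 120 °C then 200 °C
Reagents that add atoms: none
Why: Wolff–Kishner reduction turns the hindered aldehyde into the C18 methyl group and so gives the C4 gem-dimethyl group.

Step 4
Reactants: 5 abieta-8,11,13-triene
Product: 6 12,14-dibromoabieta-8,11,13-triene
Conditions: Br2 (2.3 equiv), FeBr3 (5 mol %), CH2Cl2, 0 to 20 °C, dark
Reagents that add atoms: bromine, BrBr
Why: Electrophilic aromatic bromination at the two positions ortho to the isopropyl group, the pattern known for dinitration of this ring; exclusion of light avoids benzylic bromination.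

Step 5
Reactants: 6 12,14-dibromoabieta-8,11,13-triene
Product: 7 12,14-dibromoabieta-8,11,13-trien-7-one
Conditions: CrO3, AcOH/H2O, 40 °C
Reagents that add atoms: chromium trioxide, O=[Cr](=O)=O
Why: Benzylic oxidation of the only benzylic methylene (C7), standard for dehydroabietane derivatives; the two bromines keep the arene electron-poor and protect it from ring oxidation.

Step 6
Reactants: 7 12,14-dibromoabieta-8,11,13-trien-7-one
Product: 8 12,14-dihydroxyabieta-8,11,13-trien-7-one
Conditions: Pd2(dba)3 (2 mol %), tBuXPhos (8 mol %), KOH, 1,4-dioxane/H2O, 100 °C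
Reagents that add atoms: potassium hydroxide, [K+].[OH-]
Why: Palladium-catalysed hydroxylation of aryl bromides with hydroxide, which tolerates ortho,ortho-disubstituted bromides; the bromide ortho to the ketone is further activated.

Step 7
Reactants: 8 12,14-dihydroxyabieta-8,11,13-trien-7-one
Product: 9 12,14-bis(benzyloxy)abieta-8,11,13-trien-7-one
Conditions: BnBr, K2CO3, TBAI (cat.), DMF, 60 °C
Reagents that add atoms: benzyl bromide, BrCc1ccccc1
Why: Williamson etherification of both phenols; the chelated 14-hydroxyl reacts more slowly, hence warm DMF and iodide catalysis.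

Step 8
Reactants: 9 12,14-bis(benzyloxy)abieta-8,11,13-trien-7-one
Product: 10 12,14-bis(benzyloxy)abieta-6,8,11,13-tetraen-7-yl trifluoromethanesulfonate
Conditions: KHMDS, THF, −78 °C; PhNTf2, −78 to 0 °C
Reagents that add atoms: N-phenylbis(trifluoromethanesulfonimide), O=S(=O)(N(c1ccccc1)S(=O)(=O)C(F)(F)F)C(F)(F)F
Why: Enolate O-triflation of a tetralone-type ketone; C6 is the only enolisable position.

Step 9
Reactants: 11 4,4-dimethylcyclohexane-1,3-dione
Product: 12 3-isobutoxy-6,6-dimethylcyclohex-2-en-1-one
Conditions: i-BuOH, TsOH (cat.), toluene, reflux, Dean–Stark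
Reagents that add atoms: 2-methylpropan-1-ol, CC(C)CO
Why: Acid-catalysed enol ether formation under thermodynamic control places the alkoxy group on the unhindered carbonyl carbon and leaves the ketone next to the gem-dimethyl group.

Step 10
Reactants: 12 3-isobutoxy-6,6-dimethylcyclohex-2-en-1-one
Product: 14 3-acetyl-4,4-dimethylcyclohex-2-en-1-one, via tertiary alcohol 13 (not isolated)
Conditions: ethyl vinyl ether, t-BuLi, THF, −78 to 0 °C; add 12, −78 °C; then 1 M HCl, 20 °C
Reagents that add atoms: ethyl vinyl ether, C=COCC; water, O
Why: Stork–Danheiser sequence: 1,2-addition of the acyl anion equivalent to the vinylogous ester, then acid hydrolysis with allylic transposition, unmasking both ketones with the acetyl group beside the quaternary carbon.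

Step 11
Reactants: 14 3-acetyl-4,4-dimethylcyclohex-2-en-1-one
Product: 15 2-(tert-butyldimethylsilyloxy)-4-[1-(tert-butyldimethylsilyloxy)vinyl]-5,5-dimethylcyclohexa-1,3-diene
Conditions: TBSOTf (2.5 equiv), Et3N (4 equiv), CH2Cl2, 0 °C
Reagents that add atoms: tert-butyldimethylsilyl trifluoromethanesulfonate, CC(C)(C)[Si](C)(C)OS(=O)(=O)C(F)(F)F
Why: Exhaustive soft enolisation; each ketone has only one enolisable side (the γ-position is quaternary), so a single bis(silyl enol ether) should form and no regioselective mono-enolisation is needed.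

Step 12
Reactants: 16 3-isopropylcatechol
Product: 17 3-isopropyl-1,2-benzoquinone
Conditions: Ag2O, MgSO4, Et2O, 0 °C; filtered and used at once
Reagents that add atoms: none
Why: Standard two-electron oxidation of a catechol to the ortho-quinone; the quinone is used immediately because it dimerises on standing.

Step 13
Reactants: 15 bis(silyl enol ether) triene; 17 3-isopropyl-1,2-benzoquinone
Product: 20 10-(tert-butyldimethylsilyloxy)-7-isopropyl-1,1-dimethyl-2,3-dihydrophenanthrene-4,5,6(1H)-trione (the 6'-silyloxy-1'-oxo ortho-quinone), via catechol adduct 18 (not isolated), via quinone silyl enol ether 19 (not isolated)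
Conditions: 17 (3.2 equiv), CH2Cl2, ultrasound, 20 °C; then 1 M HCl, THF, 0 °C
Reagents that add atoms: none
Why: Diels–Alder reaction of the unsubstituted C=C of the ortho-quinone with the exocyclic 2-silyloxy diene unit, the known way to this ring system from vinylcyclohexenes. The nucleophilic CH2 terminus should bond to the quinone β-carbon, giving C7'–C8' and C9'–C10'; the ring diene of 15 is blocked at its fully substituted terminus. Excess quinone dehydrogenates the adduct to the naphthoquinone, and dilute acid cleaves only the ring A' enol ether.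

Step 14
Reactants: 20 6'-silyloxy-1'-oxo ortho-quinone
Product: 22 5,6-bis(benzyloxy)-10-(tert-butyldimethylsilyloxy)-7-isopropyl-1,1-dimethyl-2,3-dihydrophenanthren-4(1H)-one (11',12'-dibenzyl ether), via naphthalenediol 21 (not isolated)
Conditions: Na2S2O4, THF/H2O, 20 °C, argon; then BnBr, K2CO3, TBAI (cat.), DMF, 40 °C
Reagents that add atoms: benzyl bromide, BrCc1ccccc1
Why: Reductive alkylation of a quinone: dithionite gives the naphthalenediol, which is benzylated before it can reoxidise; the hindered aryl silyl ether should survive carbonate in DMF.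

Step 15
Reactants: 22 11',12'-dibenzyl ether ketone
Product: 23 (4S)-5,6-bis(benzyloxy)-10-(tert-butyldimethylsilyloxy)-7-isopropyl-1,1-dimethyl-1,2,3,4-tetrahydrophenanthren-4-ol (1'S carbinol)
Conditions: RuCl[(S,S)-TsDPEN](p-cymene) (2 mol %), HCO2H/Et3N (5:2), CH2Cl2, 35 °C
Reagents that add atoms: none
Why: Noyori asymmetric transfer hydrogenation of an aryl ketone of the 1-tetralone type; by analogy with 1-tetralone the (S,S)-catalyst should give the S carbinol, which sets C1' by reagent control.

Step 16
Reactants: 23 1'S carbinol
Product: 24 (4S)-5,6-bis(benzyloxy)-8-bromo-10-(tert-butyldimethylsilyloxy)-7-isopropyl-1,1-dimethyl-1,2,3,4-tetrahydrophenanthren-4-ol (14'-bromide)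
Conditions: NBS, MeCN, −20 to 0 °C, dark
Reagents that add atoms: N-bromosuccinimide, O=C1CCC(=O)N1Br
Why: Electrophilic bromination of a 1,2-dialkoxynaphthalene at the α-position para to the 11'-ether (C14'); the other open position (C7') is shielded by the bulky 6'-silyl ether.

Step 17
Reactants: 24 14'-bromide; 10 enol triflate
Product: 27 12,14-bis(benzyloxy)-7-[(1'S)-11',12'-bis(benzyloxy)-6'-(tert-butyldimethylsilyloxy)-1'-hydroxy-20'-norabieta-5'(10'),6',8',11',13'-pentaen-14'-yl]abieta-6,8,11,13-tetraene, via aryllithium alkoxide 25 (not isolated), via arylzinc chloride 26 (not isolated)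
Conditions: 24, n-BuLi (2.05 equiv), THF, −78 °C; ZnCl2 (1.1 equiv), −78 to 20 °C; then 10, Pd(OAc)2 (5 mol %), SPhos (10 mol %), THF, 60 °C
Reagents that add atoms: none
Why: Negishi coupling of a di-ortho-substituted arylzinc with an alkenyl triflate under a bulky biarylphosphine catalyst, a combination that tolerates hindered partners; the first equivalent of base protects the carbinol as its alkoxide.

Step 18
Reactants: 27 coupled styrene
Product: 28 7β-[(1'S)-6'-(tert-butyldimethylsilyloxy)-1',11',12'-trihydroxy-20'-norabieta-5'(10'),6',8',11',13'-pentaen-14'-yl]abieta-8,11,13-triene-12,14-diol (7α-H)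
Conditions: H2 (10 bar), Pd(OH)2/C, EtOAc/EtOH, 25 to 40 °C; filtered under argon and used at once
Reagents that add atoms: none
Why: Heterogeneous hydrogenation adds cis to the α-face of C6=C7, away from the axial C10 and C4β methyl groups, giving the 7α-hydrogen and the pseudo-equatorial 7β-aryl group; hydrogenolysis of the four benzyl ethers in the same step frees the 12-, 14-, 11'- and 12'-hydroxyls.

Step 19
Reactants: 28 7β-naphthyl abietatriene hexol mono-silyl ether
Product: 30 spiro ether (ring D closed; C7–H α, C8' β and C13' α at C14'; 12-OH, 12'-enol, 11'-ketone, 6'-O-TBS, 1'-OH), via ortho-naphthoquinone 29 (not isolated)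
Conditions: Ag2O (1.1 equiv), Na2SO4, CH2Cl2 (5 mM), 0 to 20 °C, dark, argon
Reagents that add atoms: none
Why: Ag2O takes the naphthalene-11',12'-diol to ortho-quinone 29; the left ring is a 12,14-resorcinol that cannot form a quinone, so chemoselectivity needs no protecting group. In 29 C14' is the β-carbon of the C12' carbonyl, and the 14-hydroxyl, held beside it by the pseudo-equatorial 7β bond, adds in a 5-exo-trig oxa-Michael addition that forms O14–C14' and closes ring D; proton transfer leaves the C12' enol and C11' ketone in a ring that cannot rearomatise. The closest known reaction type is conjugate addition of phenols to ortho-quinones, including intramolecular spiro-etherification. The new stereocentre C14' is controlled by C7: the C7–H turns toward the isopropyl flank of ring C' and the C6 methylene toward the flat C8' side, in the reacting rotamer and in the product alike, so O14 should attack the face that places C8' on the β-face. The step needs chemoselective oxidation (resorcinol left ring, one equivalent of oxidant), O- rather than C-attack (only O14 can reach C14' in a five-membered ring) and facial selectivity (the 7α-hydrogen from step 18). High dilution suppresses intermolecular quinone reactions, and because the addition is reversible a trace of base can move the mixture toward the more stable epimer.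

Step 20
Reactants: 30 spiro ether
Product: 32 6'-O-tert-butyldimethylsilyl ether of the target (left 11-hydroxy-12-oxo quinone methide, C7=C8), via left ortho-quinone 31 (not isolated)
Conditions: (KSO3)2NO (2.5 equiv), KH2PO4 buffer, acetone/H2O, 0 to 20 °C
Reagents that add atoms: potassium nitrosodisulfonate (Fremy's salt), [K+].[K+].[O-]S(=O)(=O)N([O])S(=O)(=O)[O-]
Why: Teuber oxidation of a para-blocked, electron-rich phenol gives the ortho-quinone at the only free ortho position (C11); the axial, doubly activated C7–H then shifts to O11 (vinylogous enolisation), giving the conjugated quinone methide and erasing C7, while the reagent leaves the secondary alcohol untouched.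

Step 21
Reactants: 32 6'-O-silyl ether of the target
Product: 33 target compound (CNP0266922.1)
Conditions: TBAF, AcOH (1:1), THF, 0 °C
Reagents that add atoms: none
Why: Buffered fluoride cleavage of the aryl silyl ether; the near-neutral medium spares the quinone methide, the diosphenol and the C14' ether.

## Compound list

1 | (+)-dehydroabietic acid | CC(C)c1cc2c(cc1)[C@@]1(C)CCC[C@@](C)(C(=O)O)[C@@H]1CC2 | starting material
2 | dehydroabietinol | CC(C)c1cc2c(cc1)[C@@]1(C)CCC[C@@](C)(CO)[C@@H]1CC2 | intermediate
3 | dehydroabietinal | CC(C)c1cc2c(cc1)[C@@]1(C)CCC[C@@](C)(C=O)[C@@H]1CC2 | intermediate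
4 | dehydroabietinal hydrazone | CC(C)c1cc2c(cc1)[C@@]1(C)CCC[C@@](C)(C=NN)[C@@H]1CC2 | intermediate
5 | abieta-8,11,13-triene | CC(C)c1cc2c(cc1)[C@@]1(C)CCCC(C)(C)[C@@H]1CC2 | intermediate
6 | 12,14-dibromoabieta-8,11,13-triene | CC(C)c1c(Br)c2c(cc1Br)[C@@]1(C)CCCC(C)(C)[C@@H]1CC2 | intermediate
7 | 12,14-dibromoabieta-8,11,13-trien-7-one | CC(C)c1c(Br)c2c(cc1Br)[C@@]1(C)CCCC(C)(C)[C@@H]1CC2=O | intermediate
8 | 12,14-dihydroxyabieta-8,11,13-trien-7-one | CC(C)c1c(O)c2c(cc1O)[C@@]1(C)CCCC(C)(C)[C@@H]1CC2=O | intermediate
9 | 12,14-bis(benzyloxy)abieta-8,11,13-trien-7-one | CC(C)c1c(OCc3ccccc3)c2c(cc1OCc1ccccc1)[C@@]1(C)CCCC(C)(C)[C@@H]1CC2=O | intermediate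
10 | 12,14-bis(benzyloxy)abieta-6,8,11,13-tetraen-7-yl triflate | CC(C)c1c(OCc3ccccc3)c2c(cc1OCc1ccccc1)[C@@]1(C)CCCC(C)(C)[C@@H]1C=C2OS(=O)(=O)C(F)(F)F | intermediate
11 | 4,4-dimethylcyclohexane-1,3-dione | CC1(C)CCC(=O)CC1=O | starting material
12 | 3-isobutoxy-6,6-dimethylcyclohex-2-en-1-one | CC(C)COC1=CC(=O)C(C)(C)CC1 | intermediate
13 | 1-(1-ethoxyvinyl)-3-isobutoxy-6,6-dimethylcyclohex-2-en-1-ol | CCOC(=C)C1(O)C=C(OCC(C)C)CCC1(C)C | intermediate
14 | 3-acetyl-4,4-dimethylcyclohex-2-en-1-one | CC(=O)C1=CC(=O)CCC1(C)C | intermediate
15 | 2-(tert-butyldimethylsilyloxy)-4-[1-(tert-butyldimethylsilyloxy)vinyl]-5,5-dimethylcyclohexa-1,3-diene | C=C(O[Si](C)(C)C(C)(C)C)C1=CC(O[Si](C)(C)C(C)(C)C)=CCC1(C)C | intermediate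
16 | 3-isopropylcatechol | CC(C)c1cccc(O)c1O | starting material
17 | 3-isopropyl-1,2-benzoquinone | CC(C)C1=CC=CC(=O)C1=O | intermediate
18 | Diels–Alder adduct, catechol tautomer (ring B' 7',10'-dihydro, both silyl enol ethers intact; racemic at C10') | CC(C)c1cc2c(c(O)c1O)C1C(=C(O[Si](C)(C)C(C)(C)C)C2)C(C)(C)CC=C1O[Si](C)(C)C(C)(C)C | intermediate
19 | aromatised ortho-naphthoquinone with ring A' silyl enol ether | CC(C)C1=Cc2cc(O[Si](C)(C)C(C)(C)C)c3c(c2C(=O)C1=O)C(O[Si](C)(C)C(C)(C)C)=CCC3(C)C | intermediate
20 | 10-(tert-butyldimethylsilyloxy)-7-isopropyl-1,1-dimethyl-2,3-dihydrophenanthrene-4,5,6(1H)-trione | CC(C)C1=Cc2cc(O[Si](C)(C)C(C)(C)C)c3c(c2C(=O)C1=O)C(=O)CCC3(C)C | intermediate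
21 | 10-(tert-butyldimethylsilyloxy)-5,6-dihydroxy-7-isopropyl-1,1-dimethyl-2,3-dihydrophenanthren-4(1H)-one | CC(C)c1cc2cc(O[Si](C)(C)C(C)(C)C)c3c(c2c(O)c1O)C(=O)CCC3(C)C | intermediate
22 | 5,6-bis(benzyloxy)-10-(tert-butyldimethylsilyloxy)-7-isopropyl-1,1-dimethyl-2,3-dihydrophenanthren-4(1H)-one | CC(C)c1cc2cc(O[Si](C)(C)C(C)(C)C)c3c(c2c(OCc2ccccc2)c1OCc1ccccc1)C(=O)CCC3(C)C | intermediate
23 | (4S)-5,6-bis(benzyloxy)-10-(tert-butyldimethylsilyloxy)-7-isopropyl-1,1-dimethyl-1,2,3,4-tetrahydrophenanthren-4-ol | CC(C)c1cc2cc(O[Si](C)(C)C(C)(C)C)c3c(c2c(OCc2ccccc2)c1OCc1ccccc1)[C@@H](O)CCC3(C)C | intermediate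
24 | (4S)-5,6-bis(benzyloxy)-8-bromo-10-(tert-butyldimethylsilyloxy)-7-isopropyl-1,1-dimethyl-1,2,3,4-tetrahydrophenanthren-4-ol | CC(C)c1c(Br)c2cc(O[Si](C)(C)C(C)(C)C)c3c(c2c(OCc2ccccc2)c1OCc1ccccc1)[C@@H](O)CCC3(C)C | intermediate
25 | 14'-lithio compound as lithium 1'-alkoxide | CC(C)c1c([Li])c2cc(O[Si](C)(C)C(C)(C)C)c3c(c2c(OCc2ccccc2)c1OCc1ccccc1)[C@@H](O[Li])CCC3(C)C | intermediate
26 | 14'-(chlorozincio) compound as lithium 1'-alkoxide | CC(C)c1c([Zn]Cl)c2cc(O[Si](C)(C)C(C)(C)C)c3c(c2c(OCc2ccccc2)c1OCc1ccccc1)[C@@H](O[Li])CCC3(C)C | intermediate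
27 | coupled styrene (C6=C7; four benzyl ethers, 6'-O-TBS, 1'S-OH) | CC(C)c1c(OCc3ccccc3)c2c(cc1OCc1ccccc1)[C@@]1(C)CCCC(C)(C)[C@@H]1C=C2c1c(C(C)C)c(OCc2ccccc2)c(OCc2ccccc2)c2c1cc(O[Si](C)(C)C(C)(C)C)c1c2[C@@H](O)CCC1(C)C | intermediate
28 | key-step precursor: 7β-naphthyl abietatriene-12,14-diol with 11',12'-diol, 6'-O-TBS, 1'S-OH (7α-H) | CC(C)c1c(O)c2c(cc1O)[C@@]1(C)CCCC(C)(C)[C@@H]1C[C@@H]2c1c(C(C)C)c(O)c(O)c2c1cc(O[Si](C)(C)C(C)(C)C)c1c2[C@@H](O)CCC1(C)C | intermediate
29 | 11',12'-ortho-naphthoquinone of 28 | CC(C)c1c(O)c2c(cc1O)[C@@]1(C)CCCC(C)(C)[C@@H]1C[C@@H]2C1=C(C(C)C)C(=O)C(=O)c2c1cc(O[Si](C)(C)C(C)(C)C)c1c2[C@@H](O)CCC1(C)C | intermediate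
30 | key-step product: spiro ether (7α-H; C8' β, C13' α at C14') | CC(C)c1c2O[C@@]3([C@@H]4c2c(cc1O)[C@@]1(C)CCCC(C)(C)[C@@H]1C4)C(C(C)C)=C(O)C(=O)c1c3cc(O[Si](C)(C)C(C)(C)C)c2c1[C@@H](O)CCC2(C)C | intermediate
31 | left 11,12-ortho-quinone of the spiro ether | CC(C)C1=C2O[C@@]3([C@@H]4C2=C(C(=O)C1=O)[C@@]1(C)CCCC(C)(C)[C@@H]1C4)C(C(C)C)=C(O)C(=O)c1c3cc(O[Si](C)(C)C(C)(C)C)c2c1[C@@H](O)CCC2(C)C | intermediate
32 | 6'-O-tert-butyldimethylsilyl ether of the target | CC(C)C1=C2O[C@@]3(C4=C2C(=C(O)C1=O)[C@@]1(C)CCCC(C)(C)[C@@H]1C4)C(C(C)C)=C(O)C(=O)c1c3cc(O[Si](C)(C)C(C)(C)C)c2c1[C@@H](O)CCC2(C)C | intermediate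
33 | CNP0266922.1 | CC(C)C1=C2O[C@@]3(C4=C2C(=C(O)C1=O)[C@@]1(C)CCCC(C)(C)[C@@H]1C4)C(C(C)C)=C(O)C(=O)c1c3cc(O)c2c1[C@@H](O)CCC2(C)C | target

## Step count and risks

Total: 21 steps. Longest linear sequence: 13 steps (1 → 10 in steps 1–8, then steps 17–21). The right-half branch from 11 is 7 steps to 24, and the quinone 17 takes 1 step.

Least certain steps:

**Step 19 (key step).** The most likely failure is poor facial selectivity at C14'. Rotation about the congested C7–C14' bond may be slow, so two rotamers of quinone 29 could close to different epimers. A lesser risk is tautomerisation of 29 toward a C7=C14' quinone methide, which would scramble the relay. If the preference turns out opposite to the model, the relay would be run with the other C7 configuration, made by the Friedel–Crafts bond formation that was set aside. Ketone 9 is reduced (NaBH4) to the benzylic alcohol F1. Catalytic acid ionises F1 in the presence of arene 23, whose C14' attacks the C7 cation from the α-face to give the 7α-aryl tetrabenzyl ether F2. Hydrogenolysis gives the 7-epimeric precursor F3, and Ag2O under the conditions of step 19 closes it to the 7-epimeric spiro ether F4, which carries the same C14' configuration as 30. Oxidation as in step 20 erases C7 and rejoins the route at 32.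

**Step 13.** The electron-rich silyl enol ethers of 15 may react with the ortho-quinone through its oxygen atoms (hetero-Diels–Alder) or through the ring enol ether, instead of through the exocyclic diene. The fallback removes the second enol ether. From 14, Luche reduction of the unhindered ring ketone gives the allylic alcohol F5, and TBSOTf/Et3N gives the bis-silyl diene F6, which has an sp3 carbinol carbon (racemic). Cycloaddition with 17 and dehydrogenation give the quinone silyl ether F7. Methanolic HCl removes only the secondary silyl ether to give the hydroxy quinone F8, and MnO2 oxidises the benzylic alcohol to rejoin the route at 20.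

**Step 17.** With a di-ortho-substituted arylzinc and a triflate flanked by the 14-benzyloxy group, transmetalation may stall and protodemetalation may take over. The fallback swaps the roles of the partners: Miyaura borylation of triflate 10 (B2pin2, PdCl2(PPh3)2, KOPh) gives the alkenyl pinacolboronate F9, and Suzuki–Miyaura coupling of F9 with bromide 24 (Pd(OAc)2, SPhos, K3PO4, toluene/H2O) rejoins the route at 27.

**Step 18.** Debenzylation should be fast, but reduction of the hindered, doubly aryl-flanked alkene may be incomplete, and forcing conditions could hydrogenolyse the benzylic C1'–O bond. The fallback separates the two events: hydrogen-atom-transfer hydrogenation of 27 (Mn(dpm)3, PhSiH3, t-BuOOH, i-PrOH), which is suited to hindered alkenes and should deliver the C7 hydrogen to the open α-face, gives the saturated tetrabenzyl ether F10. Mild hydrogenolysis (H2, 1 bar, Pd/C) then rejoins the route at 28.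

**Step 20.** The nitroxyl radical may abstract hydrogen from the diosphenol instead of the left phenol, or attack at the crowded C11 may be slow. The fallback introduces O11 in two polar steps. From 30, magnesium-mediated ortho-formylation (MgCl2, Et3N, paraformaldehyde) gives the 11-aldehyde F11. Dakin oxidation under non-basic conditions gives the left catechol F12, and Ag2O oxidises F12 to the ortho-quinone, which tautomerises and rejoins the route at 32.

## Further compounds

F1 | step 19 | 12,14-bis(benzyloxy)abieta-8,11,13-trien-7-ol | CC(C)c1c(OCc3ccccc3)c2c(cc1OCc1ccccc1)[C@@]1(C)CCCC(C)(C)[C@@H]1CC2O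
F2 | step 19 | 7α-naphthyl tetrabenzyl ether (7β-H epimer of F10) | CC(C)c1c(OCc3ccccc3)c2c(cc1OCc1ccccc1)[C@@]1(C)CCCC(C)(C)[C@@H]1C[C@H]2c1c(C(C)C)c(OCc2ccccc2)c(OCc2ccccc2)c2c1cc(O[Si](C)(C)C(C)(C)C)c1c2[C@@H](O)CCC1(C)C
F3 | step 19 | 7-epimer of precursor 28 | CC(C)c1c(O)c2c(cc1O)[C@@]1(C)CCCC(C)(C)[C@@H]1C[C@H]2c1c(C(C)C)c(O)c(O)c2c1cc(O[Si](C)(C)C(C)(C)C)c1c2[C@@H](O)CCC1(C)C
F4 | step 19 | 7-epimer of spiro ether 30 (same C14' configuration) | CC(C)c1c2O[C@@]3([C@H]4c2c(cc1O)[C@@]1(C)CCCC(C)(C)[C@@H]1C4)C(C(C)C)=C(O)C(=O)c1c3cc(O[Si](C)(C)C(C)(C)C)c2c1[C@@H](O)CCC2(C)C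
F5 | step 13 | 1-(3-hydroxy-6,6-dimethylcyclohex-1-en-1-yl)ethan-1-one (racemic) | CC(=O)C1=CC(O)CCC1(C)C
F6 | step 13 | 3-(tert-butyldimethylsilyloxy)-1-[1-(tert-butyldimethylsilyloxy)vinyl]-6,6-dimethylcyclohex-1-ene (racemic) | C=C(O[Si](C)(C)C(C)(C)C)C1=CC(O[Si](C)(C)C(C)(C)C)CCC1(C)C
F7 | step 13 | 4,10-bis(tert-butyldimethylsilyloxy)-7-isopropyl-1,1-dimethyl-1,2,3,4-tetrahydrophenanthrene-5,6-dione (racemic) | CC(C)C1=Cc2cc(O[Si](C)(C)C(C)(C)C)c3c(c2C(=O)C1=O)C(O[Si](C)(C)C(C)(C)C)CCC3(C)C
F8 | step 13 | 10-(tert-butyldimethylsilyloxy)-4-hydroxy-7-isopropyl-1,1-dimethyl-1,2,3,4-tetrahydrophenanthrene-5,6-dione (racemic) | CC(C)C1=Cc2cc(O[Si](C)(C)C(C)(C)C)c3c(c2C(=O)C1=O)C(O)CCC3(C)C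
F9 | step 17 | 12,14-bis(benzyloxy)abieta-6,8,11,13-tetraen-7-yl pinacolboronate | CC(C)c1c(OCc3ccccc3)c2c(cc1OCc1ccccc1)[C@@]1(C)CCCC(C)(C)[C@@H]1C=C2B1OC(C)(C)C(C)(C)O1
F10 | step 18 | 7β-naphthyl tetrabenzyl ether (7α-H), saturated at C6–C7 | CC(C)c1c(OCc3ccccc3)c2c(cc1OCc1ccccc1)[C@@]1(C)CCCC(C)(C)[C@@H]1C[C@@H]2c1c(C(C)C)c(OCc2ccccc2)c(OCc2ccccc2)c2c1cc(O[Si](C)(C)C(C)(C)C)c1c2[C@@H](O)CCC1(C)C
F11 | step 20 | 11-formyl derivative of spiro ether 30 | CC(C)c1c2O[C@@]3([C@@H]4c2c(c(C=O)c1O)[C@@]1(C)CCCC(C)(C)[C@@H]1C4)C(C(C)C)=C(O)C(=O)c1c3cc(O[Si](C)(C)C(C)(C)C)c2c1[C@@H](O)CCC2(C)C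
F12 | step 20 | 11,12-catechol of the spiro ether | CC(C)c1c2O[C@@]3([C@@H]4c2c(c(O)c1O)[C@@]1(C)CCCC(C)(C)[C@@H]1C4)C(C(C)C)=C(O)C(=O)c1c3cc(O[Si](C)(C)C(C)(C)C)c2c1[C@@H](O)CCC2(C)C
A1 | alternative 1 | spiro nitro alcohol cycloadduct | CC(C)c1c2O[C@@]3([C@@H]4c2c(c(OCOC)c1OCOC)[C@@]1(C)CCCC(C)(C)[C@@H]1C4)[C@@H](C(C)C)[C@H]([N+](=O)[O-])[C@H](O)c1c3cc(OCOC)c2c1[C@@H](O[Si](C)(C)C(C)(C)C)CCC2(C)C
A2 | alternative 2 | tetracyclic left-half benzofuran carrying the ring A'B' aryl group | CC(C)c1c2oc(-c4cc(OC)c5c(c4C(=O)OC)[C@@H](OC(C)=O)CCC5(C)C)c3c2c(c(OC)c1OC)[C@@]1(C)CCCC(C)(C)[C@@H]1C3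
A3 | alternative 3 | protected spiro naphthalenone with a C6' pinacolboronate | CC(C)c1c2O[C@@]3([C@@H]4c2c(c(OCOC)c1OCOC)[C@@]1(C)CCCC(C)(C)[C@@H]1C4)C(C(C)C)=C(OCOC)C(=O)c1c3cc(B3OC(C)(C)C(C)(C)O3)c2c1[C@@H](O[Si](C)(C)C(C)(C)C)CCC2(C)C
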